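Ring A is disconnected across the C5–C4a bond and traced to a squarate: C5, C6, C7 and C8 (para oxygens at C5 and C8 flanking the C6 side chain and the C7 oxygen) are the four squarate carbons, while C4a and C8a are the C5=C6 bond of a preformed 3-aryl-4-pyranone that already holds rings C and B. Heating a 4-methoxy-4-(pyranon-2-yl)cyclobutenone opens it to a dienylketene that closes onto pyranone C5 and tautomerises, giving in one operation the hexasubstituted chromone with free 5-OH, 6-allyl, 7-isopropoxy and 8-OMe groups. Selective deisopropylation and allyl-to-prenyl cross-metathesis complete 6-prenylisocaviunin.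

Key step: step 5

Remark: every chiral intermediate is racemic; compounds with a single stereocentre are written without a stereodescriptor, and the prenyl double bond of the target needs no E/Z label.

Step 1
Reactants: 1 diisopropyl squarate; 2 allylmagnesium bromide
Product: 4 3-allyl-4-isopropoxycyclobut-3-ene-1,2-dione, via tertiary carbinol 3 (not isolated)
Conditions: 2 (1.05 equiv), THF, −78 °C; 1 M HCl quench; crude 3, conc. HCl (cat.), CH2Cl2, rt
Reagents that add atoms: none
Why: Grignard 1,2-addition to one vinylogous-ester carbonyl of the squarate should give racemic carbinol 3, and acid then ionises the tertiary hydroxyl with help from the distal isopropoxy group so that capture of water and loss of isopropanol deliver the alkylcyclobutenedione (the standard squarate-to-cyclobutenedione transposition), under conditions mild enough to leave the terminal alkene in place.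

Step 2
Reactants: 5 4H-pyran-4-one
Product: 7 3-bromo-4H-pyran-4-one, via trans-dibromide 6 (not isolated)
Conditions: Br2 (1.0 equiv), CH2Cl2, 0 °C; then Et3N, 0 °C to rt
Reagents that add atoms: bromine, BrBr
Why: bromine should add anti across the enol-ether-like C2=C3 bond and triethylamine then removes the acidic C3 proton with loss of the anomeric C2 bromide, the usual addition–elimination α-bromination of an enone, with one equivalent of bromine limiting 3,5-dibromination.

Step 3
Reactants: 7 3-bromo-4H-pyran-4-one; 8 2,4,5-trimethoxyphenylboronic acid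
Product: 9 3-(2,4,5-trimethoxyphenyl)-4H-pyran-4-one
Conditions: Pd(OAc)2 (3 mol %), SPhos (6 mol %), K3PO4, toluene/H2O (10:1), 80 °C
Reagents that add atoms: none
Why: Suzuki–Miyaura coupling of the α-bromoenone with an electron-rich ortho-substituted arylboronic acid, for which the Pd(OAc)2/SPhos system turns over hindered partners quickly while the biphasic phosphate base spares the base-sensitive pyranone and limits protodeboronation.

Step 4
Reactants: 9 3-(2,4,5-trimethoxyphenyl)-4H-pyran-4-one; 4 3-allyl-4-isopropoxycyclobut-3-ene-1,2-dione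
Product: 12 2-allyl-3-isopropoxy-4-methoxy-4-[4-oxo-5-(2,4,5-trimethoxyphenyl)-4H-pyran-2-yl]cyclobut-2-en-1-one (racemic), via 6-lithiopyranone 10 (not isolated), via lithium alkoxide 11 (not isolated)
Conditions: lithium 2,2,6,6-tetramethylpiperidide (from 2,2,6,6-tetramethylpiperidine and n-butyllithium), THF, −78 °C; add 4, −78 °C; then MeOTf (1.2 equiv), −78 to −20 °C
Reagents that add atoms: methyl trifluoromethanesulfonate, COS(=O)(=O)C(F)(F)F
Why: the hindered amide should remove the unhindered C6–H next to the ring oxygen (C2–H is shielded by the twisted 2-methoxyaryl group) as in known α-metalations of chromones and 4-pyranones, the vinyllithium then adds 1,2 to the more electrophilic ketone-type carbonyl of 4 (the one flanking the isopropoxy carbon, the other being a vinylogous ester), and the tertiary lithium alkoxide is O-methylated by methyl triflate far faster than the neutral pyranone carbonyl, the new quaternary centre being formed as a racemate because it is erased in step 5.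

Step 5
Reactants: 12 2-allyl-3-isopropoxy-4-methoxy-4-[4-oxo-5-(2,4,5-trimethoxyphenyl)-4H-pyran-2-yl]cyclobut-2-en-1-one
Product: 15 6-allyl-5-hydroxy-7-isopropoxy-8-methoxy-3-(2,4,5-trimethoxyphenyl)-4H-chromen-4-one, via dienylketene 13 (not isolated), via dienone 14 (not isolated)
Conditions: degassed toluene (0.02 M), 110 °C
Reagents that add atoms: none
Why: Proposed new method: thermal conrotatory 4π opening of the cyclobutenone C1–C4 bond should give dienylketene 13, whose ketene carbon then bonds to C5 of the pyranone C5=C6 bond in a disrotatory 6π electrocyclisation (ring A is closed as a six-membered carbocycle by pericyclic C5–C4a bond formation onto the existing ring C), and dienone 14, whose C4a hydrogen lies between two carbonyl groups, enolises at once to the hydrogen-bonded 5-hydroxychromone. The closest known reaction type is the Moore-type ring expansion of 4-aryl, 4-heteroaryl and 4-alkenyl 4-alkoxycyclobutenones to hydroquinone monoethers; a 4-pyranon-2-yl arm has not been used, but its C5=C6 bond is only weakly aromatic and C5 is the nucleophilic α-carbon of a vinylogous ester, polarity-matched to the electrophilic ketene carbon, so it should react at least as readily as furyl or aryl arms. The selectivity required is torquoselective outward rotation of the C4 methoxy group, the normal preference for an oxygen donor on the breaking bond, which swings the pyranonyl group inward toward the ketene. The positions of 5-OH, 6-allyl, 7-isopropoxy and 8-OMe follow from the connectivity of the cyclobutenone alone, and the two para oxygens emerge differentiated without protecting groups. No stereocentre is created in the product: the racemic carbinol centre of 12 becomes aromatic C8 and the transient C4a centre of 14 is lost on tautomerisation.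

Step 6
Reactants: 15 6-allyl-5-hydroxy-7-isopropoxy-8-methoxy-3-(2,4,5-trimethoxyphenyl)-4H-chromen-4-one
Product: 16 6-allyl-5,7-dihydroxy-8-methoxy-3-(2,4,5-trimethoxyphenyl)-4H-chromen-4-one
Conditions: BCl3 (1 M in CH2Cl2, 3 equiv), CH2Cl2, −78 to 0 °C; then H2O
Reagents that add atoms: none
Why: boron trichloride cleaves secondary alkyl aryl ethers by an ionising pathway much faster than methyl ethers at low temperature, so the isopropyl group should leave as 2-chloropropane while the 8-OMe and ring B methoxy groups (none peri to the carbonyl) and the terminal alkene are retained, and the step is placed before the metathesis so that no Lewis acid meets the acid-sensitive prenyl group.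

Step 7
Reactants: 16 6-allyl-5,7-dihydroxy-8-methoxy-3-(2,4,5-trimethoxyphenyl)-4H-chromen-4-one; 17 2-methyl-2-butene
Product: 18 6-prenylisocaviunin
Conditions: 17/CH2Cl2 (1:1), second-generation Hoveyda–Grubbs catalyst RuCl2(H2IMes)(=CH-C6H4-2-OiPr) (5 mol %), 40 °C, sealed tube
Reagents that add atoms: none
Why: olefin cross-metathesis of a terminal allylarene with excess 2-methyl-2-butene is a standard allyl-to-prenyl conversion that tolerates free phenols with second-generation ruthenium carbenes and is driven by loss of propene, and the new trisubstituted alkene carries two identical methyl groups so no E/Z question arises.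

Compound list
1 | diisopropyl squarate (3,4-diisopropoxycyclobut-3-ene-1,2-dione) | CC(C)OC1=C(OC(C)C)C(=O)C1=O | starting material
2 | allylmagnesium bromide | C=CC[Mg]Br | starting material
3 | 4-allyl-4-hydroxy-2,3-diisopropoxycyclobut-2-en-1-one (racemic, not isolated) | C=CCC1(O)C(OC(C)C)=C(OC(C)C)C1=O | intermediate
4 | 3-allyl-4-isopropoxycyclobut-3-ene-1,2-dione | C=CCC1=C(OC(C)C)C(=O)C1=O | intermediate
5 | 4H-pyran-4-one | O=c1ccocc1 | starting material
6 | trans-2,3-dibromo-2,3-dihydro-4H-pyran-4-one (racemic, one enantiomer drawn, not isolated) | O=C1C=CO[C@H](Br)[C@H]1Br | intermediate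
7 | 3-bromo-4H-pyran-4-one | O=c1ccocc1Br | intermediate
8 | 2,4,5-trimethoxyphenylboronic acid | COc1cc(OC)c(B(O)O)cc1OC | starting material
9 | 3-(2,4,5-trimethoxyphenyl)-4H-pyran-4-one | COc1cc(OC)c(-c2coccc2=O)cc1OC | intermediate
10 | 6-lithio-3-(2,4,5-trimethoxyphenyl)-4H-pyran-4-one (not isolated) | [Li]c1cc(=O)c(-c2cc(OC)c(OC)cc2OC)co1 | intermediate
11 | lithium 3-allyl-2-isopropoxy-4-oxo-1-[4-oxo-5-(2,4,5-trimethoxyphenyl)-4H-pyran-2-yl]cyclobut-2-en-1-olate (racemic, not isolated) | C=CCC1=C(OC(C)C)C([O-])(c2cc(=O)c(-c3cc(OC)c(OC)cc3OC)co2)C1=O.[Li+] | intermediate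
12 | 2-allyl-3-isopropoxy-4-methoxy-4-[4-oxo-5-(2,4,5-trimethoxyphenyl)-4H-pyran-2-yl]cyclobut-2-en-1-one (racemic) | C=CCC1=C(OC(C)C)C(OC)(c2cc(=O)c(-c3cc(OC)c(OC)cc3OC)co2)C1=O | intermediate
13 | 2-allyl-3-isopropoxy-4-methoxy-4-[4-oxo-5-(2,4,5-trimethoxyphenyl)-4H-pyran-2-yl]buta-1,3-dien-1-one, pyranonyl group cis to the ketene-bearing carbon (dienylketene, not isolated) | C=CCC(=C=O)/C(OC(C)C)=C(/OC)c1cc(=O)c(-c2cc(OC)c(OC)cc2OC)co1 | intermediate
14 | 6-allyl-7-isopropoxy-8-methoxy-3-(2,4,5-trimethoxyphenyl)-4aH-chromene-4,5-dione (racemic, not isolated) | C=CCC1=C(OC(C)C)C(OC)=C2OC=C(c3cc(OC)c(OC)cc3OC)C(=O)C2C1=O | intermediate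
15 | 6-allyl-5-hydroxy-7-isopropoxy-8-methoxy-3-(2,4,5-trimethoxyphenyl)-4H-chromen-4-one | C=CCc1c(O)c2c(=O)c(-c3cc(OC)c(OC)cc3OC)coc2c(OC)c1OC(C)C | intermediate
16 | 6-allyl-5,7-dihydroxy-8-methoxy-3-(2,4,5-trimethoxyphenyl)-4H-chromen-4-one | C=CCc1c(O)c2c(=O)c(-c3cc(OC)c(OC)cc3OC)coc2c(OC)c1O | intermediate
17 | 2-methyl-2-butene | CC=C(C)C | starting material
18 | 6-prenylisocaviunin, 5,7-dihydroxy-8-methoxy-6-(3-methylbut-2-enyl)-3-(2,4,5-trimethoxyphenyl)-4H-chromen-4-one | COc1cc(OC)c(-c2coc3c(OC)c(O)c(CC=C(C)C)c(O)c3c2=O)cc1OC | target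

Total step count: 7.
Longest linear sequence: 6 steps (steps 2, 3, 4, 5, 6 and 7, from 4H-pyran-4-one 5); the squarate branch (step 1) joins at step 4.

Steps most likely to fail

Step 5. The cross-conjugated pyranone C5=C6 bond may not enter the 6π closure cleanly, so that ketene 13 is lost to dimerisation or to capture by traces of nucleophile, or the electron-rich 5-hydroxychromone degrades on prolonged heating. The fallback uses known chemistry only, sets out from dione 4 and returns at 15. It replaces the pyranonyl arm by a dihydropyranyl arm, a well-precedented cyclic alkenyl arm of this ring expansion, which keeps the ring oxygen tied into ring C and so preserves the distinction between O1 and 5-OH. Bought 2,3-dihydro-4H-pyran-4-one would be reduced under Luche conditions (NaBH4, CeCl3·7H2O, MeOH) to 3,4-dihydro-2H-pyran-4-ol F1 and silylated (TIPSCl, imidazole) to 4-(triisopropylsilyloxy)-3,4-dihydro-2H-pyran F2. Lithiation at the enol ether CH (tert-butyllithium, THF, −78 to 0 °C, as for glycals), addition to 4 at −78 °C and a methyl triflate quench should give 2-allyl-3-isopropoxy-4-methoxy-4-[4-(triisopropylsilyloxy)-3,4-dihydro-2H-pyran-6-yl]cyclobut-2-en-1-one F3. Thermolysis in toluene, the known alkenyl-arm ring expansion, should give 6-allyl-7-isopropoxy-8-methoxy-4-(triisopropylsilyloxy)chroman-5-ol F4. Desilylation with TBAF would give 6-allyl-7-isopropoxy-8-methoxychromane-4,5-diol F5, and MnO2 oxidation of the benzylic carbinol would give 6-allyl-5-hydroxy-7-isopropoxy-8-methoxychroman-4-one F6. Palladium-catalysed ketone α-arylation with 1-bromo-2,4,5-trimethoxybenzene (Pd(OAc)2, XPhos, sodium tert-butoxide, toluene, 80 °C) would give 6-allyl-5-hydroxy-7-isopropoxy-8-methoxy-3-(2,4,5-trimethoxyphenyl)chroman-4-one F7, and dehydrogenation with DDQ in dioxane would deliver 15. This fallback is much longer than the main line, and its last two operations (α-arylation beside a free phenol, DDQ beside an allylarene) are its own weak points.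

Step 4. Removal of the shielded C2–H may compete with removal of C6–H and give the regioisomeric adduct; proton transfer from the doubly activated allylic CH2 of 4 to the vinyllithium is a second concern. The fallback is a blocking-group route that sets out from bromide 7 and returns at 15. Bromide 7 would be lithiated between the ring oxygen and the bromine-bearing carbon with in situ silylation (lithium 2,2,6,6-tetramethylpiperidide, Me3SiCl, THF, −78 °C) to give 3-bromo-2-(trimethylsilyl)-4H-pyran-4-one F8. Anhydrous Suzuki coupling with 8 (Pd(OAc)2, SPhos, K3PO4, toluene) would give 3-(2,4,5-trimethoxyphenyl)-2-(trimethylsilyl)-4H-pyran-4-one F9, in which C6–H is the only proton next to the ring oxygen. The conditions of step 4 should then give 2-allyl-3-isopropoxy-4-methoxy-4-[4-oxo-5-(2,4,5-trimethoxyphenyl)-6-(trimethylsilyl)-4H-pyran-2-yl]cyclobut-2-en-1-one F10, and those of step 5 should give 6-allyl-5-hydroxy-7-isopropoxy-8-methoxy-3-(2,4,5-trimethoxyphenyl)-2-(trimethylsilyl)-4H-chromen-4-one F11. Fluoride protodesilylation (TBAF, AcOH, THF) returns 15.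

Step 7. Ruthenium hydride species may move the allyl double bond into conjugation with ring A, giving a propenyl isomer that cannot be carried on, or turnover may stall through chelation of the carbene by the neighbouring hydroxyl groups. The fallback is oxidative cleavage followed by Wittig olefination; it sets out from 16 and returns at 18. Cleavage of the terminal alkene (OsO4 cat., NaIO4, 2,6-lutidine, dioxane/H2O) would give 2-[5,7-dihydroxy-8-methoxy-4-oxo-3-(2,4,5-trimethoxyphenyl)-4H-chromen-6-yl]acetaldehyde F12, in equilibrium with its lactol on a neighbouring hydroxyl. Excess isopropylidenetriphenylphosphorane (from isopropyltriphenylphosphonium iodide and n-butyllithium, THF, −78 °C to rt, the extra equivalents being taken up by the two phenols) should then give 18. Periodate oxidation of the phenol para to the 8-OMe group is the risk of this fallback; the hydrogen bond to the C4 carbonyl should slow it.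

Further compounds
F1 | step 5 | 3,4-dihydro-2H-pyran-4-ol (racemic) | OC1C=COCC1
F2 | step 5 | 4-(triisopropylsilyloxy)-3,4-dihydro-2H-pyran (racemic) | CC(C)[Si](OC1C=COCC1)(C(C)C)C(C)C
F3 | step 5 | 2-allyl-3-isopropoxy-4-methoxy-4-[4-(triisopropylsilyloxy)-3,4-dihydro-2H-pyran-6-yl]cyclobut-2-en-1-one (diastereomer mixture, racemic) | C=CCC1=C(OC(C)C)C(OC)(C2=CC(O[Si](C(C)C)(C(C)C)C(C)C)CCO2)C1=O
F4 | step 5 | 6-allyl-7-isopropoxy-8-methoxy-4-(triisopropylsilyloxy)chroman-5-ol (racemic) | C=CCc1c(O)c2C(O[Si](C(C)C)(C(C)C)C(C)C)CCOc2c(OC)c1OC(C)C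
F5 | step 5 | 6-allyl-7-isopropoxy-8-methoxychromane-4,5-diol (racemic) | C=CCc1c(O)c2C(O)CCOc2c(OC)c1OC(C)C
F6 | step 5 | 6-allyl-5-hydroxy-7-isopropoxy-8-methoxychroman-4-one | C=CCc1c(O)c2C(=O)CCOc2c(OC)c1OC(C)C
F7 | step 5 | 6-allyl-5-hydroxy-7-isopropoxy-8-methoxy-3-(2,4,5-trimethoxyphenyl)chroman-4-one (racemic) | C=CCc1c(O)c2C(=O)C(c3cc(OC)c(OC)cc3OC)COc2c(OC)c1OC(C)C
F8 | step 4 | 3-bromo-2-(trimethylsilyl)-4H-pyran-4-one | C[Si](C)(C)c1occc(=O)c1Br
F9 | step 4 | 3-(2,4,5-trimethoxyphenyl)-2-(trimethylsilyl)-4H-pyran-4-one | COc1cc(OC)c(-c2c([Si](C)(C)C)occc2=O)cc1OC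
F10 | step 4 | 2-allyl-3-isopropoxy-4-methoxy-4-[4-oxo-5-(2,4,5-trimethoxyphenyl)-6-(trimethylsilyl)-4H-pyran-2-yl]cyclobut-2-en-1-one (racemic) | C=CCC1=C(OC(C)C)C(OC)(c2cc(=O)c(-c3cc(OC)c(OC)cc3OC)c([Si](C)(C)C)o2)C1=O
F11 | step 4 | 6-allyl-5-hydroxy-7-isopropoxy-8-methoxy-3-(2,4,5-trimethoxyphenyl)-2-(trimethylsilyl)-4H-chromen-4-one | C=CCc1c(O)c2c(=O)c(-c3cc(OC)c(OC)cc3OC)c([Si](C)(C)C)oc2c(OC)c1OC(C)C
F12 | step 7 | 2-[5,7-dihydroxy-8-methoxy-4-oxo-3-(2,4,5-trimethoxyphenyl)-4H-chromen-6-yl]acetaldehyde | O=CCc1c(O)c2c(=O)c(-c3cc(OC)c(OC)cc3OC)coc2c(OC)c1O
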